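## Retrosynthetic overview

- The target is (13R)-13-hydroxylabd-8(17)-ene-15,19-dioic acid (4S,5R,9S,10R,13R; C19 acid axial on C4). Both acids come from a 13,15,19-triol by a late double oxidation. The C19 alcohol comes from a chiral ester, and a temporary C3 ketone is removed by radical deoxygenation.
- Key disconnection: C4–C5 and C9–C10 are cut together, giving an open-chain (E,E)-diene α-methyl β-keto ester. In the forward sense ring A closes first (C4 to C5), ring B second (C10 to C9), and the C8 radical is then oxidised to the C8=C17 methylene.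
- Enabling feature: the exocyclic C8=C17 methylene on ring B next to C9, the methyl-bearing ring-fusion carbon C10, and the C19 carboxyl on quaternary C4 of ring A. C19 plus a temporary C3 carbonyl make C4 a radical-forming β-dicarbonyl carbon. The C5=C10 and C8=C9 alkenes of a 1,5-diene map onto both rings, and C8=C17 is the mark left by the terminating tertiary radical.
- The precursor is made by dianion alkylation of (−)-8-phenylmenthyl 2-methylacetoacetate with a C15 allylic bromide from (2E,6E)-farnesol. C13 is set at the start by Sharpless epoxidation and Red-Al opening.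

Key step: step 8

Remark (assumption): the non-chelated α-methyl β-keto ester radical of the (−)-8-phenylmenthyl ester is taken to react on the face away from the phenyl ring, with the ester C=O s-cis to the ketone carbon, which gives the 4β-ester/10β-methyl series; should the opposite sense be found, (+)-8-phenylmenthol would be used in step 6 with nothing else changed.

## Route

Step 1
Reactants: 1 (2E,6E)-farnesol
Product: 2 (2R,3R)-2,3-epoxyfarnesol
Conditions: Ti(OiPr)4 (cat.), D-(−)-diethyl tartrate (cat.), t-BuOOH, 4 Å MS, CH2Cl2, −20 °C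
Reagents that add atoms: tert-butyl hydroperoxide, CC(C)(C)OO
Why: Sharpless asymmetric epoxidation is hydroxyl-directed, so only the C2=C3 alkene reacts, and the D-(−)-tartrate should deliver oxygen to the face that gives the (2R,3R) epoxide, which fixes the later C13 configuration.

Step 2
Reactants: 2 (2R,3R)-2,3-epoxyfarnesol
Product: 3 (3R,6E)-3,7,11-trimethyldodeca-6,10-diene-1,3-diol
Conditions: Red-Al, THF, 0 °C → rt; aq. Rochelle salt
Reagents that add atoms: none
Why: Reductive opening of a 2,3-epoxy alcohol by the alkoxy-aluminate delivers hydride intramolecularly to C2, so the 1,3-diol should form and the C3–O bond, hence the (R) carbinol, stays untouched.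

Step 3
Reactants: 3 (3R,6E)-3,7,11-trimethyldodeca-6,10-diene-1,3-diol
Product: 4 (4R)-2,2-di-tert-butyl-4-[(3E)-4,8-dimethylnona-3,7-dien-1-yl]-4-methyl-1,3,2-dioxasilinane
Conditions: t-Bu2Si(OTf)2, 2,6-lutidine, CH2Cl2, 0 °C → rt
Reagents that add atoms: di-tert-butylsilyl bis(trifluoromethanesulfonate), CC(C)(C)[Si](OS(=O)(=O)C(F)(F)F)(OS(=O)(=O)C(F)(F)F)C(C)(C)C
Why: Silylene acetal formation of a 1,3-diol ties up the tertiary hydroxyl (so it cannot capture C8 in step 8) and the primary hydroxyl in one six-membered ring that should be stable to base, acetic acid and radicals.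

Step 4
Reactants: 4 silylene acetal
Product: 5 (2E,6E)-9-[(4R)-2,2-di-tert-butyl-4-methyl-1,3,2-dioxasilinan-4-yl]-2,6-dimethylnona-2,6-dien-1-ol
Conditions: SeO2 (cat.), t-BuOOH, salicylic acid (cat.), CH2Cl2, 0 °C → rt, stopped at partial conversion, 4 recycled
Reagents that add atoms: selenium dioxide, O=[Se]=O (catalytic oxygen carrier); tert-butyl hydroperoxide, CC(C)(C)OO (terminal oxidant)
Why: Selenium dioxide allylic oxidation (ene reaction, then [2,3]-sigmatropic shift) should attack the (E)-methyl of the terminal dimethyl-substituted alkene in preference to the internal alkene and give the (E)-allylic alcohol.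

Step 5
Reactants: 5 allylic alcohol
Product: 6 (4R)-4-[(3E,7E)-9-bromo-4,8-dimethylnona-3,7-dien-1-yl]-2,2-di-tert-butyl-4-methyl-1,3,2-dioxasilinane
Conditions: CBr4, PPh3, CH2Cl2, 0 °C; used crude
Reagents that add atoms: carbon tetrabromide, BrC(Br)(Br)Br
Why: The Appel reaction should convert the primary allylic alcohol by SN2 under neutral conditions, without allylic transposition or loss of the E geometry.

Step 6
Reactants: 7 ethyl 2-methyl-3-oxobutanoate; 8 (−)-8-phenylmenthol, (1R,2S,5R)-5-methyl-2-(2-phenylpropan-2-yl)cyclohexan-1-ol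
Product: 9 (1R,2S,5R)-8-phenylmenthyl 2-methyl-3-oxobutanoate (both C2 epimers)
Conditions: DMAP (cat.), toluene, reflux, 4 Å MS (ethanol removed)
Reagents that add atoms: none
Why: DMAP-catalysed transesterification of a β-keto ester is driven by removal of ethanol, and the epimeric α-centre is of no consequence because it becomes a radical in step 8.

Step 7
Reactants: 9 (−)-8-phenylmenthyl 2-methyl-3-oxobutanoate; 6 allylic bromide
Product: 11 (1R,2S,5R)-8-phenylmenthyl (6E,10E)-13-[(4R)-2,2-di-tert-butyl-4-methyl-1,3,2-dioxasilinan-4-yl]-2,6,10-trimethyl-3-oxotrideca-6,10-dienoate (both C2 epimers), via sodium lithium dianion 10 (not isolated)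
Conditions: NaH, THF, 0 °C; n-BuLi, 0 °C; then 6, 0 °C → rt; aq. NH4Cl
Reagents that add atoms: none
Why: In β-keto ester dianion alkylation the terminal (γ) carbanion is the more reactive site and should displace the primary allylic bromide by SN2, joining the future C2 to C1 with both E alkenes intact.

Step 8
Reactants: 11 open-chain (E,E)-diene α-methyl β-keto ester
Product: 12 (1R,2S,5R)-8-phenylmenthyl (13R)-13,15-(di-tert-butylsilanediyldioxy)-3-oxolabd-8(17)-en-19-oate (trans-decalin; 4α-Me, 4β-ester axial, 5α-H, 9α-H, 10β-Me)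
Conditions: Mn(OAc)3·2H2O (2.2 equiv), Cu(OAc)2·H2O (1 equiv), degassed AcOH, 25–40 °C
Reagents that add atoms: none
Why: Mn(III) oxidises the β-keto ester to a planar C4 radical (both C2 epimers of 11 converge on it), which adds to C5 of the (E)-C5=C10 alkene (6-endo-trig, ring A); the tertiary C10 radical then adds to C9 of the (E)-C8=C9 alkene (6-endo-trig, ring B, forming C9–C10), and Cu(II) oxidises the tertiary C8 radical with loss of a C17 hydrogen to the C8=C17 methylene. The closest known reaction type is the Mn(OAc)3/Cu(OAc)2 oxidative free-radical polyene cyclisation of α-methyl β-keto esters, including its 8-phenylmenthyl ester variant. At C4 the radical reacts with the ester carbon anti to the C3 carbonyl oxygen, so the ester ends axial (4β) and the methyl equatorial, while the phenyl ring of the auxiliary covers one face of the radical and sends C5 to the other, which sets the absolute configuration. C5 and C10 follow from anti addition across the E alkene in a chair transition state (trans fusion, 5α-H, 10β-Me), and C9 from the chair closure of ring B, which places C11 of the E alkene equatorial (9α-H). The step needs facial selectivity (from the auxiliary), 6-endo regioselectivity (the methyl groups on C10 and C8 make the inner alkene carbons the hindered ones) and exocyclic termination (Cu(II)-mediated hydrogen loss from the unhindered C17 methyl); the C13 oxygen is locked in the silylene so that it cannot capture C8.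

Step 9
Reactants: 12 bicyclic β-keto ester
Product: 13 (1R,2S,5R)-8-phenylmenthyl (13R)-13,15-(di-tert-butylsilanediyldioxy)-3β-hydroxylabd-8(17)-en-19-oate
Conditions: NaBH4, THF/MeOH, 0 °C
Reagents that add atoms: none
Why: Borohydride should reduce only the C3 ketone (the hindered ester is inert), with axial hydride delivery from the α-face giving the equatorial 3β-alcohol; this centre is temporary and either epimer serves.

Step 10
Reactants: 13 3β-alcohol
Product: 14 (1R,2S,5R)-8-phenylmenthyl (13R)-13,15-(di-tert-butylsilanediyldioxy)-3β-(imidazol-1-ylcarbothioyloxy)labd-8(17)-en-19-oate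
Conditions: 1,1'-thiocarbonyldiimidazole, DMAP (cat.), 1,2-dichloroethane, 80 °C
Reagents that add atoms: 1,1'-thiocarbonyldiimidazole, S=C(n1ccnc1)n1ccnc1
Why: Neutral thioacylation (first half of the Barton–McCombie deoxygenation) avoids a free alkoxide and therefore retro-aldol opening of ring A at the β-hydroxy ester.

Step 11
Reactants: 14 imidazolyl thiocarbonate
Product: 15 (1R,2S,5R)-8-phenylmenthyl (13R)-13,15-(di-tert-butylsilanediyldioxy)labd-8(17)-en-19-oate
Conditions: Bu3SnH, AIBN (cat.), toluene, 100 °C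
Reagents that add atoms: none
Why: In the Barton–McCombie deoxygenation the stannyl radical adds to C=S, β-scission gives the secondary C3 radical and hydrogen transfer removes the temporary oxygen; the ester, silylene and exocyclic alkene should be inert.

Step 12
Reactants: 15 3-deoxy silylene ester
Product: 16 (1R,2S,5R)-8-phenylmenthyl (13R)-13,15-dihydroxylabd-8(17)-en-19-oate
Conditions: TBAF, THF, rt → 50 °C
Reagents that add atoms: none
Why: Fluoride cleaves both Si–O bonds under non-acidic conditions, so the 13-hydroxy-8(17)-ene system is not exposed to acid (no 8,13-ether formation) and the hindered ester stays.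

Step 13
Reactants: 16 diol ester
Product: 17 (13R)-labd-8(17)-ene-13,15,19-triol
Conditions: LiAlH4 (excess), THF, 0 °C → reflux; aq. NaOH work-up; auxiliary 8 recovered
Reagents that add atoms: none
Why: Hydride reduction is the reliable way to cleave the hindered axial neopentyl ester; it should give the C19 alcohol and release the auxiliary, while the isolated alkene is inert.

Step 14
Reactants: 17 triol
Product: 18 (13R)-13-hydroxylabd-8(17)-ene-15,19-dial
Conditions: Dess–Martin periodinane, NaHCO3, CH2Cl2, 0 °C → rt; used at once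
Reagents that add atoms: none
Why: Dess–Martin oxidation should convert both primary alcohols (including the neopentyl C19) to aldehydes; the tertiary C13 hydroxyl cannot be oxidised, and the buffer suppresses β-elimination of the 13-hydroxy aldehyde.

Step 15
Reactants: 18 dialdehyde
Product: 19 (13R)-13-hydroxylabd-8(17)-ene-15,19-dioic acid (target)
Conditions: NaClO2, NaH2PO4, 2-methyl-2-butene, t-BuOH/H2O, rt
Reagents that add atoms: sodium chlorite, [Na+].[O-]Cl=O
Why: Pinnick oxidation should take both aldehydes to the acids without touching the tertiary alcohol, with 2-methyl-2-butene scavenging hypochlorous acid to protect the C8=C17 alkene.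

## Compound list

1 | (2E,6E)-farnesol | OC/C=C(\C)CC/C=C(\C)CCC=C(C)C | starting material
2 | (2R,3R)-2,3-epoxyfarnesol | OC[C@H]1O[C@]1(C)CC/C=C(\C)CCC=C(C)C | intermediate
3 | (3R,6E)-3,7,11-trimethyldodeca-6,10-diene-1,3-diol | OCC[C@](C)(O)CC/C=C(\C)CCC=C(C)C | intermediate
4 | (4R)-2,2-di-tert-butyl-4-[(3E)-4,8-dimethylnona-3,7-dien-1-yl]-4-methyl-1,3,2-dioxasilinane | CC(C)(C)[Si]1(C(C)(C)C)OCC[C@@](C)(CC/C=C(\C)CCC=C(C)C)O1 | intermediate
5 | (2E,6E)-9-[(4R)-2,2-di-tert-butyl-4-methyl-1,3,2-dioxasilinan-4-yl]-2,6-dimethylnona-2,6-dien-1-ol | CC(C)(C)[Si]1(C(C)(C)C)OCC[C@@](C)(CC/C=C(\C)CC/C=C(\C)CO)O1 | intermediate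
6 | (4R)-4-[(3E,7E)-9-bromo-4,8-dimethylnona-3,7-dien-1-yl]-2,2-di-tert-butyl-4-methyl-1,3,2-dioxasilinane | CC(C)(C)[Si]1(C(C)(C)C)OCC[C@@](C)(CC/C=C(\C)CC/C=C(\C)CBr)O1 | intermediate
7 | ethyl 2-methyl-3-oxobutanoate | CCOC(=O)C(C)C(C)=O | starting material
8 | (−)-8-phenylmenthol, (1R,2S,5R)-5-methyl-2-(2-phenylpropan-2-yl)cyclohexan-1-ol | O[C@@H]1C[C@H](C)CC[C@H]1C(C)(C)c1ccccc1 | starting material
9 | (1R,2S,5R)-8-phenylmenthyl 2-methyl-3-oxobutanoate (both C2 epimers) | CC(=O)C(C)C(=O)O[C@@H]1C[C@H](C)CC[C@H]1C(C)(C)c1ccccc1 | intermediate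
10 | sodium lithium dianion (1,3-dienolate) of 9 | C=C([O-])C(C)=C([O-])O[C@@H]1C[C@H](C)CC[C@H]1C(C)(C)c1ccccc1.[Na+].[Li+] | intermediate
11 | (1R,2S,5R)-8-phenylmenthyl (6E,10E)-13-[(4R)-2,2-di-tert-butyl-4-methyl-1,3,2-dioxasilinan-4-yl]-2,6,10-trimethyl-3-oxotrideca-6,10-dienoate (both C2 epimers) | CC(C(=O)CC/C(C)=C/CC/C(C)=C/CC[C@]1(C)CCO[Si](C(C)(C)C)(C(C)(C)C)O1)C(=O)O[C@@H]1C[C@H](C)CC[C@H]1C(C)(C)c1ccccc1 | intermediate
12 | (1R,2S,5R)-8-phenylmenthyl (13R)-13,15-(di-tert-butylsilanediyldioxy)-3-oxolabd-8(17)-en-19-oate | C=C1CC[C@@H]2[C@](C)(CCC(=O)[C@]2(C)C(=O)O[C@@H]2C[C@H](C)CC[C@H]2C(C)(C)c2ccccc2)[C@H]1CC[C@]1(C)CCO[Si](C(C)(C)C)(C(C)(C)C)O1 | intermediate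
13 | (1R,2S,5R)-8-phenylmenthyl (13R)-13,15-(di-tert-butylsilanediyldioxy)-3β-hydroxylabd-8(17)-en-19-oate | C=C1CC[C@@H]2[C@](C)(CC[C@H](O)[C@]2(C)C(=O)O[C@@H]2C[C@H](C)CC[C@H]2C(C)(C)c2ccccc2)[C@H]1CC[C@]1(C)CCO[Si](C(C)(C)C)(C(C)(C)C)O1 | intermediate
14 | (1R,2S,5R)-8-phenylmenthyl (13R)-13,15-(di-tert-butylsilanediyldioxy)-3β-(imidazol-1-ylcarbothioyloxy)labd-8(17)-en-19-oate | C=C1CC[C@@H]2[C@](C)(CC[C@H](OC(=S)n3ccnc3)[C@]2(C)C(=O)O[C@@H]2C[C@H](C)CC[C@H]2C(C)(C)c2ccccc2)[C@H]1CC[C@]1(C)CCO[Si](C(C)(C)C)(C(C)(C)C)O1 | intermediate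
15 | (1R,2S,5R)-8-phenylmenthyl (13R)-13,15-(di-tert-butylsilanediyldioxy)labd-8(17)-en-19-oate | C=C1CC[C@@H]2[C@](C)(CCC[C@]2(C)C(=O)O[C@@H]2C[C@H](C)CC[C@H]2C(C)(C)c2ccccc2)[C@H]1CC[C@]1(C)CCO[Si](C(C)(C)C)(C(C)(C)C)O1 | intermediate
16 | (1R,2S,5R)-8-phenylmenthyl (13R)-13,15-dihydroxylabd-8(17)-en-19-oate | C=C1CC[C@@H]2[C@](C)(CCC[C@]2(C)C(=O)O[C@@H]2C[C@H](C)CC[C@H]2C(C)(C)c2ccccc2)[C@H]1CC[C@@](C)(O)CCO | intermediate
17 | (13R)-labd-8(17)-ene-13,15,19-triol | C=C1CC[C@@H]2[C@](C)(CCC[C@]2(C)CO)[C@H]1CC[C@@](C)(O)CCO | intermediate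
18 | (13R)-13-hydroxylabd-8(17)-ene-15,19-dial | C=C1CC[C@@H]2[C@](C)(CCC[C@]2(C)C=O)[C@H]1CC[C@@](C)(O)CC=O | intermediate
19 | (13R)-13-hydroxylabd-8(17)-ene-15,19-dioic acid (4S,5R,9S,10R,13R) | C=C1CC[C@@H]2[C@](C)(CCC[C@]2(C)C(=O)O)[C@H]1CC[C@@](C)(O)CC(=O)O | target

## Step count and risks

Total steps: 15. Longest linear sequence: 14 (steps 1–5 and 7–15, from farnesol); step 6 is a one-step side branch.

**1. Step 8.** What may go wrong: weak or inverted facial discrimination of the non-chelated tertiary radical by the auxiliary, and non-regioselective hydrogen loss at C8.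

Fallback (chelation control on the α-unsubstituted ester, then C-methylation), setting out from 6 and returning at 17. Commercial (+)-8-phenylmenthol and 2,2,6-trimethyl-4H-1,3-dioxin-4-one (xylene, 140 °C) give (1S,2R,5S)-8-phenylmenthyl acetoacetate F1. NaH, then n-BuLi, converts it into its sodium lithium dianion F2, which is alkylated with 6 to the open-chain α-unsubstituted β-keto ester F3. Mn(OAc)3/Cu(OAc)2 with Yb(OTf)3 in CF3CH2OH cyclises the chelated enol radical, for which this auxiliary is known to give high facial control, to the bicyclic 3-oxo ester F4. Methylation (K2CO3, MeI, acetone) should enter from the α-face, away from the C10 methyl, to give the 4α-methyl-4β-ester F5. The operations of steps 9–12 then give the 3β-alcohol F6, the imidazolyl thiocarbonate F7, the 3-deoxy silylene ester F8 and the diol ester F9, and LiAlH4 reduces F9 to 17.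

**2. Step 4.** What may go wrong: competing allylic oxidation at the internal trisubstituted alkene and over-oxidation, so that little of the terminal alcohol is obtained.

Fallback (terminal alkene cleavage and olefination instead of C–H oxidation), setting out from 4 and returning at 5. NBS in aqueous THF at 0 °C should attack the terminal alkene selectively to give the bromohydrin F10. K2CO3 in MeOH closes it to the terminal epoxide F11, and periodic acid in THF/ether cleaves this to the aldehyde F12. A Wittig reaction with ethyl 2-(triphenylphosphoranylidene)propanoate gives the (E)-enoate F13, and DIBAL-H at −78 °C reduces it to 5.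

**3. Step 10.** What may go wrong: slow or incomplete acylation of the neopentyl 3β-hydroxyl next to the quaternary C4 with its bulky axial ester, or ring opening by retro-aldol if forced with base.

Fallback (hydrazone reduction instead of alcohol deoxygenation), setting out from 12 and returning at 15. TsNHNH2 in EtOH at 80 °C gives the C3 tosylhydrazone F14. Catecholborane in CHCl3 at 0 °C, then NaOAc·3H2O at reflux, reduces it to the methylene compound 15, bypassing steps 9–11.

Further compounds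
F1 | step 8 | (1S,2R,5S)-8-phenylmenthyl 3-oxobutanoate | CC(=O)CC(=O)O[C@H]1C[C@@H](C)CC[C@@H]1C(C)(C)c1ccccc1
F2 | step 8 | sodium lithium dianion (1,3-dienolate) of F1 | C=C([O-])C=C([O-])O[C@H]1C[C@@H](C)CC[C@@H]1C(C)(C)c1ccccc1.[Na+].[Li+]
F3 | step 8 | (1S,2R,5S)-8-phenylmenthyl (6E,10E)-13-[(4R)-2,2-di-tert-butyl-4-methyl-1,3,2-dioxasilinan-4-yl]-6,10-dimethyl-3-oxotrideca-6,10-dienoate | O=C(CC(=O)O[C@H]1C[C@@H](C)CC[C@@H]1C(C)(C)c1ccccc1)CC/C(C)=C/CC/C(C)=C/CC[C@]1(C)CCO[Si](C(C)(C)C)(C(C)(C)C)O1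
F4 | step 8 | (1S,2R,5S)-8-phenylmenthyl (13R)-13,15-(di-tert-butylsilanediyldioxy)-3-oxo-18-norlabd-8(17)-en-19-oate (C4-H, ester equatorial; enolisable) | C=C1CC[C@@H]2[C@](C)(CCC(=O)[C@H]2C(=O)O[C@H]2C[C@@H](C)CC[C@@H]2C(C)(C)c2ccccc2)[C@H]1CC[C@]1(C)CCO[Si](C(C)(C)C)(C(C)(C)C)O1
F5 | step 8 | (1S,2R,5S)-8-phenylmenthyl (13R)-13,15-(di-tert-butylsilanediyldioxy)-3-oxolabd-8(17)-en-19-oate | C=C1CC[C@@H]2[C@](C)(CCC(=O)[C@]2(C)C(=O)O[C@H]2C[C@@H](C)CC[C@@H]2C(C)(C)c2ccccc2)[C@H]1CC[C@]1(C)CCO[Si](C(C)(C)C)(C(C)(C)C)O1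
F6 | step 8 | (1S,2R,5S)-8-phenylmenthyl (13R)-13,15-(di-tert-butylsilanediyldioxy)-3β-hydroxylabd-8(17)-en-19-oate | C=C1CC[C@@H]2[C@](C)(CC[C@H](O)[C@]2(C)C(=O)O[C@H]2C[C@@H](C)CC[C@@H]2C(C)(C)c2ccccc2)[C@H]1CC[C@]1(C)CCO[Si](C(C)(C)C)(C(C)(C)C)O1
F7 | step 8 | (1S,2R,5S)-8-phenylmenthyl (13R)-13,15-(di-tert-butylsilanediyldioxy)-3β-(imidazol-1-ylcarbothioyloxy)labd-8(17)-en-19-oate | C=C1CC[C@@H]2[C@](C)(CC[C@H](OC(=S)n3ccnc3)[C@]2(C)C(=O)O[C@H]2C[C@@H](C)CC[C@@H]2C(C)(C)c2ccccc2)[C@H]1CC[C@]1(C)CCO[Si](C(C)(C)C)(C(C)(C)C)O1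
F8 | step 8 | (1S,2R,5S)-8-phenylmenthyl (13R)-13,15-(di-tert-butylsilanediyldioxy)labd-8(17)-en-19-oate | C=C1CC[C@@H]2[C@](C)(CCC[C@]2(C)C(=O)O[C@H]2C[C@@H](C)CC[C@@H]2C(C)(C)c2ccccc2)[C@H]1CC[C@]1(C)CCO[Si](C(C)(C)C)(C(C)(C)C)O1
F9 | step 8 | (1S,2R,5S)-8-phenylmenthyl (13R)-13,15-dihydroxylabd-8(17)-en-19-oate | C=C1CC[C@@H]2[C@](C)(CCC[C@]2(C)C(=O)O[C@H]2C[C@@H](C)CC[C@@H]2C(C)(C)c2ccccc2)[C@H]1CC[C@@](C)(O)CCO
F10 | step 4 | (4R)-4-[(3E)-7-bromo-8-hydroxy-4,8-dimethylnon-3-en-1-yl]-2,2-di-tert-butyl-4-methyl-1,3,2-dioxasilinane (both C7 epimers) | CC(C)(C)[Si]1(C(C)(C)C)OCC[C@@](C)(CC/C=C(\C)CCC(Br)C(C)(C)O)O1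
F11 | step 4 | (4R)-2,2-di-tert-butyl-4-[(3E)-6-(3,3-dimethyloxiran-2-yl)-4-methylhex-3-en-1-yl]-4-methyl-1,3,2-dioxasilinane (both epoxide epimers) | CC(C)(C)[Si]1(C(C)(C)C)OCC[C@@](C)(CC/C=C(\C)CCC2OC2(C)C)O1
F12 | step 4 | (4E)-7-[(4R)-2,2-di-tert-butyl-4-methyl-1,3,2-dioxasilinan-4-yl]-4-methylhept-4-enal | CC(C)(C)[Si]1(C(C)(C)C)OCC[C@@](C)(CC/C=C(\C)CCC=O)O1
F13 | step 4 | ethyl (2E,6E)-9-[(4R)-2,2-di-tert-butyl-4-methyl-1,3,2-dioxasilinan-4-yl]-2,6-dimethylnona-2,6-dienoate | CC(C)(C)[Si]1(C(C)(C)C)OCC[C@@](C)(CC/C=C(\C)CC/C=C(\C)C(=O)OCC)O1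
F14 | step 10 | C3 p-toluenesulfonylhydrazone of 12 | C=C1CC[C@@H]2[C@](C)(CCC(=NNS(=O)(=O)c3ccc(C)cc3)[C@]2(C)C(=O)O[C@@H]2C[C@H](C)CC[C@H]2C(C)(C)c2ccccc2)[C@H]1CC[C@]1(C)CCO[Si](C(C)(C)C)(C(C)(C)C)O1
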